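**Retrosynthetic overview**
- The route rests on the ketone carbon C7', which joins ring carbon C4 of the tetrahydrofuran (O1, C2–C5) to the syringyl ring; C4 is α to this carbonyl, so it can be epimerised and the 3,4-trans arrangement is the thermodynamic one.
- After deprotection, C4–C7' and C7'–aryl are cut in one operation, back to a C4 iodide (either epimer), carbon monoxide and a syringyl boronic acid; C4 is set at this stage.
- The iodide comes from the 4-hydroxytetrahydrofuran, whose ring (the only ring formed) is closed by O1–C5 etherification of a 1,2,4-triol.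
- The triol derives from an Evans syn-aldol of a crotonyl imide dienolate with O-benzylvanillin, which sets C2 and C3; both aromatic rings are purchased.

Key step: step 10

Remark: the tetrahydrofuran is numbered O1, C2 (guaiacyl carbon), C3 (CH2O carbon), C4, C5 throughout and the ketone carbon is C7'; 4-benzyloxy-3-methoxybenzaldehyde is taken as a purchased material in place of vanillin.

**Step 1**
Reactants: 1 (S)-4-benzyl-2-oxazolidinone; 2 (E)-but-2-enoyl chloride (crotonyl chloride)
Product: 4 (S)-4-benzyl-3-[(E)-but-2-enoyl]oxazolidin-2-one, via lithium oxazolidinide 3 (not isolated)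
Conditions: n-BuLi, THF, −78 °C; then 2, −78 → 0 °C
Reagents that add atoms: none
Why: N-acylation of the lithium amide of the auxiliary by an acid chloride is the standard route to Evans imides; at −78 °C attack at the carbonyl outruns conjugate addition, and no stereocentre is formed.

**Step 2**
Reactants: 4 (S)-4-benzyl-3-[(E)-but-2-enoyl]oxazolidin-2-one; 5 4-benzyloxy-3-methoxybenzaldehyde (O-benzylvanillin)
Product: 8 (S)-4-benzyl-3-[(2S,3S)-3-(4-benzyloxy-3-methoxyphenyl)-2-ethenyl-3-hydroxypropanoyl]oxazolidin-2-one, via dibutylboron dienolate 6 (not isolated), via dibutylboron aldolate 7 (not isolated)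
Conditions: Bu2BOTf, Et3N, CH2Cl2, −78 → 0 °C; then 5, −78 → 0 °C; then pH 7 buffer, MeOH, 30% H2O2, 0 °C
Reagents that add atoms: none
Why: Evans syn-aldol reaction: soft enolisation at the γ-carbon gives the (Z)-boron dienolate, which reacts through its α-carbon in a closed Zimmerman–Traxler chair on the face away from the benzyl group of the (S)-auxiliary, setting the (2S,3S) syn pair that becomes C3 and C2 of the tetrahydrofuran (2,3-trans after ring closure).

**Step 3**
Reactants: 8 aldol adduct
Product: 9 (1S,2R)-1-(4-benzyloxy-3-methoxyphenyl)-2-ethenylpropane-1,3-diol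
Conditions: LiBH4, MeOH (1 equiv), THF, 0 °C
Reagents that add atoms: none
Why: Reductive removal of the auxiliary with LiBH4 (hydride attack on the exocyclic imide carbonyl, assisted by the β-hydroxyl) gives the primary alcohol without touching the vinyl group, and the former α-carbon is no longer epimerisable.

**Step 4**
Reactants: 9 (1S,2R)-1-(4-benzyloxy-3-methoxyphenyl)-2-ethenylpropane-1,3-diol
Product: 10 (1S,2R)-1-(4-benzyloxy-3-methoxyphenyl)-2-[(tert-butyldimethylsilyloxy)methyl]but-3-en-1-ol
Conditions: TBSCl, imidazole, CH2Cl2, 0 °C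
Reagents that add atoms: tert-butyldimethylsilyl chloride, CC(C)(C)[Si](C)(C)Cl
Why: Steric differentiation in silylation: TBSCl with imidazole at 0 °C reacts at the primary hydroxyl well ahead of the hindered secondary benzylic one.

**Step 5**
Reactants: 10 silyl ether
Product: 11 (1S,2R,3RS)-1-(4-benzyloxy-3-methoxyphenyl)-2-[(tert-butyldimethylsilyloxy)methyl]butane-1,3,4-triol (both C3 epimers)
Conditions: OsO4 (cat.), NMO, acetone/H2O, rt
Reagents that add atoms: N-methylmorpholine N-oxide, C[N+]1([O-])CCOCC1; water, O (the two hydroxyl oxygens are delivered through OsO4)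
Why: Upjohn dihydroxylation of the terminal alkene by catalytic OsO4 with NMO as reoxidant; the new carbinol (future C4) may form as both epimers because this centre is erased at the radical stage of step 10.

**Step 6**
Reactants: 11 triol (both C3 epimers)
Product: 13 (2S,3S,4RS)-2-(4-benzyloxy-3-methoxyphenyl)-3-[(tert-butyldimethylsilyloxy)methyl]tetrahydrofuran-4-ol (both C4 epimers; 2,3-trans), via primary tosylate 12 (not isolated)
Conditions: TsCl, pyridine, CH2Cl2, 0 °C → rt; then 50 °C
Reagents that add atoms: none
Why: Selective sulfonylation of the primary hydroxyl followed by intramolecular Williamson etherification (5-exo-tet attack of the benzylic hydroxyl on C5) closes the tetrahydrofuran; the benzylic C–O bond is not broken, so C2 and C3 keep the aldol configuration, and in pyridine the neutral secondary hydroxyl next to the sulfonate does not close an oxirane at a competitive rate.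

**Step 7**
Reactants: 13 tetrahydrofuran-4-ol (both C4 epimers)
Product: 14 (2S,3R,4RS)-2-(4-benzyloxy-3-methoxyphenyl)-3-[(tert-butyldimethylsilyloxy)methyl]-4-iodotetrahydrofuran (both C4 epimers)
Conditions: I2, PPh3, imidazole, toluene, 70 °C
Reagents that add atoms: iodine, II
Why: Appel-type iodination (Garegg–Samuelsson conditions) through the alkoxyphosphonium salt with SN2 entry of iodide; imidazole buffers the medium for the silyl and benzylic ethers, and the C4 epimer ratio is of no consequence.

**Step 8**
Reactants: 15 4-bromo-2,6-dimethoxyphenol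
Product: 16 2-benzyloxy-5-bromo-1,3-dimethoxybenzene
Conditions: BnBr, K2CO3, DMF, rt
Reagents that add atoms: benzyl bromide, BrCc1ccccc1
Why: Williamson etherification of the hindered but acidic 2,6-dimethoxyphenoxide with benzyl bromide.

**Step 9**
Reactants: 16 2-benzyloxy-5-bromo-1,3-dimethoxybenzene
Product: 19 (4-benzyloxy-3,5-dimethoxyphenyl)boronic acid, via aryllithium 17 (not isolated), via lithium triisopropoxyborate 18 (not isolated)
Conditions: n-BuLi, THF, −78 °C; B(OiPr)3, −78 °C → rt; then 1 M HCl, 0 °C
Reagents that add atoms: triisopropyl borate, CC(C)OB(OC(C)C)OC(C)C; water, O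
Why: Bromine–lithium exchange at −78 °C is faster than any ortho-metalation, and trapping of the aryllithium with the borate ester followed by mild acidic hydrolysis gives the boronic acid (lithiation–borylation).

**Step 10**
Reactants: 14 4-iodotetrahydrofuran (both C4 epimers); 19 (4-benzyloxy-3,5-dimethoxyphenyl)boronic acid
Product: 21 [(2S,3R,4S)-2-(4-benzyloxy-3-methoxyphenyl)-3-[(tert-butyldimethylsilyloxy)methyl]tetrahydrofuran-4-yl](4-benzyloxy-3,5-dimethoxyphenyl)methanone, via C4-epimeric ketone 20 (not isolated)
Conditions: Pd(PPh3)4 (5 mol %), K2CO3, CO (45 atm), C6H6/H2O, hν (Xe lamp, Pyrex), rt; then DBU, CH2Cl2, rt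
Reagents that add atoms: carbon monoxide, [C-]#[O+]
Why: Light-excited zerovalent palladium transfers an electron to the C4–I bond of either epimer of 14, the resulting planar C4 radical adds CO to form C4–C7', the acyl radical is captured by palladium as an acyl complex of divalent palladium, and transmetallation with the borate of 19 followed by reductive elimination forms C7'–aryl and returns zerovalent palladium. The closest known reaction type is the light-promoted palladium-catalysed carbonylative Suzuki-type coupling of unactivated secondary alkyl iodides with arylboronic acids, applied here to a 4-iodotetrahydrofuran. No ring is closed, and the only new stereocentre is C4. It is controlled first by CO capture on the radical face anti to the adjacent C3 silyloxymethyl group and then thermodynamically, since C4 is α to the new ketone and DBU equilibrates any 3,4-cis ketone 20 through the enolate to the all-trans 21. The step needs carbonylation to outrun direct alkyl–aryl coupling, reduction and β-elimination, which the high CO pressure and the radical character at C4 (a C4 anion or alkylmetal would expel the C5 oxygen) should secure. Because both iodide epimers give the same radical, no stereocontrol at C4 is demanded of the precursor, and the electron-rich aroyl chromophore with a π,π* lowest triplet is not expected to undergo photochemical hydrogen abstraction under Pyrex-filtered light.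

**Step 11**
Reactants: 21 silyl-protected ketone
Product: 22 [(2S,3R,4S)-2-(4-benzyloxy-3-methoxyphenyl)-3-(hydroxymethyl)tetrahydrofuran-4-yl](4-benzyloxy-3,5-dimethoxyphenyl)methanone
Conditions: Bu4NF, AcOH, THF, 0 °C → rt
Reagents that add atoms: none
Why: Fluoride cleavage of the primary silyl ether driven by the Si–F bond; acetic acid buffering keeps the medium from opening the β-alkoxy ketone, and C4 is already in its thermodynamic configuration.

**Step 12**
Reactants: 22 di-O-benzyl ether of the target
Product: 23 [(2S,3R,4S)-2-(4-hydroxy-3-methoxyphenyl)-3-(hydroxymethyl)tetrahydrofuran-4-yl](4-hydroxy-3,5-dimethoxyphenyl)methanone (CNP0169680.1)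
Conditions: H2 (1 atm), 10% Pd/C, EtOAc, rt
Reagents that add atoms: none
Why: Catalytic hydrogenolysis of the two aryl benzyl ethers, which are cleaved faster than the electron-rich aryl ketone is reduced or the benzylic C2–O1 ring bond is cut, so the reaction is stopped once both benzyl groups are gone; no stereocentre is touched.

**Compound list**
1 | (S)-4-benzyl-2-oxazolidinone | O=C1N[C@@H](Cc2ccccc2)CO1 | starting material
2 | (E)-but-2-enoyl chloride (crotonyl chloride) | C/C=C/C(Cl)=O | starting material
3 | N-lithio-(S)-4-benzyl-2-oxazolidinone | [Li]N1[C@@H](Cc2ccccc2)COC1=O | intermediate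
4 | (S)-4-benzyl-3-[(E)-but-2-enoyl]oxazolidin-2-one | C/C=C/C(=O)N1[C@@H](Cc2ccccc2)COC1=O | intermediate
5 | 4-benzyloxy-3-methoxybenzaldehyde (O-benzylvanillin) | COc1cc(C=O)ccc1OCc1ccccc1 | starting material
6 | (Z)-O-dibutylboron dienolate of 4 | C=C/C=C(\OB(CCCC)CCCC)N1[C@@H](Cc2ccccc2)COC1=O | intermediate
7 | O-dibutylboron aldolate of 8 | COc1cc([C@@H](OB(CCCC)CCCC)[C@H](C=C)C(=O)N2[C@@H](Cc3ccccc3)COC2=O)ccc1OCc1ccccc1 | intermediate
8 | (S)-4-benzyl-3-[(2S,3S)-3-(4-benzyloxy-3-methoxyphenyl)-2-ethenyl-3-hydroxypropanoyl]oxazolidin-2-one | COc1cc([C@@H](O)[C@H](C=C)C(=O)N2[C@@H](Cc3ccccc3)COC2=O)ccc1OCc1ccccc1 | intermediate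
9 | (1S,2R)-1-(4-benzyloxy-3-methoxyphenyl)-2-ethenylpropane-1,3-diol | COc1cc([C@@H](O)[C@H](C=C)CO)ccc1OCc1ccccc1 | intermediate
10 | (1S,2R)-1-(4-benzyloxy-3-methoxyphenyl)-2-[(tert-butyldimethylsilyloxy)methyl]but-3-en-1-ol | COc1cc([C@@H](O)[C@H](C=C)CO[Si](C)(C)C(C)(C)C)ccc1OCc1ccccc1 | intermediate
11 | (1S,2R,3RS)-1-(4-benzyloxy-3-methoxyphenyl)-2-[(tert-butyldimethylsilyloxy)methyl]butane-1,3,4-triol, both C3 epimers | COc1cc([C@@H](O)[C@H](C(O)CO)CO[Si](C)(C)C(C)(C)C)ccc1OCc1ccccc1 | intermediate
12 | 4-O-(p-toluenesulfonyl) derivative of triol 11, both C3 epimers | COc1cc([C@@H](O)[C@H](C(O)COS(=O)(=O)c2ccc(C)cc2)CO[Si](C)(C)C(C)(C)C)ccc1OCc1ccccc1 | intermediate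
13 | (2S,3S,4RS)-2-(4-benzyloxy-3-methoxyphenyl)-3-[(tert-butyldimethylsilyloxy)methyl]tetrahydrofuran-4-ol, 2,3-trans, both C4 epimers | COc1cc([C@H]2OCC(O)[C@@H]2CO[Si](C)(C)C(C)(C)C)ccc1OCc1ccccc1 | intermediate
14 | (2S,3R,4RS)-2-(4-benzyloxy-3-methoxyphenyl)-3-[(tert-butyldimethylsilyloxy)methyl]-4-iodotetrahydrofuran, 2,3-trans, both C4 epimers | COc1cc([C@H]2OCC(I)[C@@H]2CO[Si](C)(C)C(C)(C)C)ccc1OCc1ccccc1 | intermediate
15 | 4-bromo-2,6-dimethoxyphenol | Oc1c(OC)cc(Br)cc1OC | starting material
16 | 2-benzyloxy-5-bromo-1,3-dimethoxybenzene | COc1cc(Br)cc(OC)c1OCc1ccccc1 | intermediate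
17 | (4-benzyloxy-3,5-dimethoxyphenyl)lithium | [Li]c1cc(OC)c(OCc2ccccc2)c(OC)c1 | intermediate
18 | lithium (4-benzyloxy-3,5-dimethoxyphenyl)triisopropoxyborate | [Li+].COc1cc([B-](OC(C)C)(OC(C)C)OC(C)C)cc(OC)c1OCc1ccccc1 | intermediate
19 | (4-benzyloxy-3,5-dimethoxyphenyl)boronic acid | COc1cc(B(O)O)cc(OC)c1OCc1ccccc1 | intermediate
20 | (2S,3R,4R) C4 epimer of 21 (3,4-cis ketone) | COc1cc([C@H]2OC[C@H](C(=O)c3cc(OC)c(OCc4ccccc4)c(OC)c3)[C@@H]2CO[Si](C)(C)C(C)(C)C)ccc1OCc1ccccc1 | intermediate
21 | [(2S,3R,4S)-2-(4-benzyloxy-3-methoxyphenyl)-3-[(tert-butyldimethylsilyloxy)methyl]tetrahydrofuran-4-yl](4-benzyloxy-3,5-dimethoxyphenyl)methanone, all-trans | COc1cc([C@H]2OC[C@@H](C(=O)c3cc(OC)c(OCc4ccccc4)c(OC)c3)[C@@H]2CO[Si](C)(C)C(C)(C)C)ccc1OCc1ccccc1 | intermediate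
22 | [(2S,3R,4S)-2-(4-benzyloxy-3-methoxyphenyl)-3-(hydroxymethyl)tetrahydrofuran-4-yl](4-benzyloxy-3,5-dimethoxyphenyl)methanone | COc1cc([C@H]2OC[C@@H](C(=O)c3cc(OC)c(OCc4ccccc4)c(OC)c3)[C@@H]2CO)ccc1OCc1ccccc1 | intermediate
23 | [(2S,3R,4S)-2-(4-hydroxy-3-methoxyphenyl)-3-(hydroxymethyl)tetrahydrofuran-4-yl](4-hydroxy-3,5-dimethoxyphenyl)methanone (CNP0169680.1) | COc1cc([C@H]2OC[C@@H](C(=O)c3cc(OC)c(O)c(OC)c3)[C@@H]2CO)ccc1O | target

**Step count**
Total: 12 steps. Longest linear sequence: 10 steps (steps 1–7, then 10–12); the boronic acid branch (steps 8–9) is 2 steps.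

**Steps most likely to fail**

Step 10. The C4 radical may be reduced, or its alkylpalladium form may eliminate, before CO is taken up; direct coupling without CO may compete; or the ketone may not reach the trans form. The fallback sets out from 16 and 14 and makes the ketone by a cross-electrophile coupling in which the carbonyl carbon arrives with the aryl partner. Bromide 16 is lithiated as in step 9 (n-BuLi, THF, −78 °C) and the aryllithium 17 is quenched with CO2 to give 4-benzyloxy-3,5-dimethoxybenzoic acid F1. Oxalyl chloride with catalytic DMF in CH2Cl2 converts it into 4-benzyloxy-3,5-dimethoxybenzoyl chloride F2. F2 and iodide 14 are then joined by the known nickel-catalysed reductive acylation of secondary alkyl halides with aroyl chlorides (NiCl2(dme), 4,4'-di-tert-butyl-2,2'-bipyridine, Zn, MgCl2, DMA, rt). This also passes through the C4 radical, so both iodide epimers are used, and it needs neither light nor CO pressure. DBU in CH2Cl2 then equilibrates the ketone epimers, and the route is rejoined at 21.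

Step 6. Sulfonylation may occur at a secondary hydroxyl, or the vicinal hydroxy sulfonate may close to an oxirane instead of undergoing the 5-exo displacement. The fallback sets out from triol 11 and forms the other ether bond, O1–C2. Catalytic camphorsulfonic acid in CH2Cl2 at 0 °C ionises the electron-rich benzylic alcohol, and the primary hydroxyl traps the cation in a 5-membered closure. The aryl group should settle trans to the C3 substituent, which is the configuration the aldol had already set. The fallback makes no new compound and returns to the route at 13.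

Step 7. E2 elimination from the alkoxyphosphonium intermediate, or acid-promoted loss of the silyl ether on heating, may erode the iodide. The fallback sets out from 13 and separates activation from displacement. Tf2O and pyridine in CH2Cl2 at −30 °C give (2S,3R,4RS)-2-(4-benzyloxy-3-methoxyphenyl)-3-[(tert-butyldimethylsilyloxy)methyl]tetrahydrofuran-4-yl trifluoromethanesulfonate F3. Bu4NI in toluene from −30 °C to rt displaces the triflate without heating, and the route is rejoined at 14.

**Further compounds**
F1 | step 10 | 4-benzyloxy-3,5-dimethoxybenzoic acid | COc1cc(C(=O)O)cc(OC)c1OCc1ccccc1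
F2 | step 10 | 4-benzyloxy-3,5-dimethoxybenzoyl chloride | COc1cc(C(Cl)=O)cc(OC)c1OCc1ccccc1
F0 | step 6 | none | none
F3 | step 7 | (2S,3R,4RS)-2-(4-benzyloxy-3-methoxyphenyl)-3-[(tert-butyldimethylsilyloxy)methyl]tetrahydrofuran-4-yl trifluoromethanesulfonate | COc1cc([C@H]2OCC(OS(=O)(=O)C(F)(F)F)[C@@H]2CO[Si](C)(C)C(C)(C)C)ccc1OCc1ccccc1
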